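**Retrosynthetic overview**
- The target is cut back, by C4 acetylation and C3 acylation with (2S,3S)-2,3-epoxy-2-methylbutanoic acid (Sharpless epoxidation of angelyl alcohol), to a cis-eudesmane 3,4-diol-8-one, and this, by C7 epimerisation and hydrogenation, to its 1,11-diene.
- Ring A is cut at C1=C2 by ring-rearrangement metathesis. The feature used is that ring B (C5–C10), with its C8 ketone, the cis branches on C5 and C10 and the three-carbon branch on C7, is the cyclohexanone core of a 4,6-dimethylbicyclo[2.2.2]oct-5-en-2-one. Its methyl-bearing bridge alkene (C1=C11) holds C1 of ring A and the future isopropyl group.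
- The bicycle comes from PhI(OAc)2/MeOH dearomatisation of 2-methoxy-4,6-dimethylphenol and an endo Diels–Alder reaction with an enantiopure vinyl ketone that carries C2–C4 and the C3 oxygen. C15 then enters by chelation-controlled MeMgBr addition, and the C9 carbonyl is removed while C8 is unmasked (NaBH4; H3O+; SmI2).
- Order of ring formation: ring B as the bicycle (step 5), ring A by metathesis (step 9); the epoxide is made in a separate branch (step 14).

Key step: step 9

Remarks. Atoms carry eudesmane numbers (C1–C15). Assumption: (3R,4R)-hexa-1,5-diene-3,4-diol, the divinyl glycol of the D-mannitol series, is bought as the single enantiomer.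

**Step 1**
Reactants: 1 2-methoxy-4-methylphenol (creosol)
Product: 2 2-hydroxy-3-methoxy-5-methylbenzaldehyde
Conditions: MgCl2, Et3N, (CH2O)n, MeCN, reflux
Reagents that add atoms: formaldehyde (as paraformaldehyde), C=O
Why: Casnati–Skattebøl ortho-formylation, in which the magnesium phenoxide delivers formaldehyde to the only free ortho position (the para position carries the methyl group) and a second formaldehyde takes up the hydride.

**Step 2**
Reactants: 2 2-hydroxy-3-methoxy-5-methylbenzaldehyde
Product: 4 2-methoxy-4,6-dimethylphenol, via 2-(hydroxymethyl)-6-methoxy-4-methylphenol 3 (not isolated)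
Conditions: H2 (3 atm), Pd/C, AcOH, 40 °C
Reagents that add atoms: none
Why: Hydrogenolysis of an electron-rich ortho-hydroxybenzaldehyde over palladium in acetic acid runs through the benzylic alcohol 3 to the methyl group and should leave the arene, the phenol and the methyl ether untouched.

**Step 3**
Reactants: 5 (3R,4R)-hexa-1,5-diene-3,4-diol
Product: 6 (3R,4R)-4-(methoxymethoxy)hexa-1,5-dien-3-ol
Conditions: NaH (1.0 equiv), THF, 0 °C; MOMCl (1.0 equiv), 0 °C to rt
Reagents that add atoms: chloromethyl methyl ether, COCCl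
Why: Williamson-type monoalkylation of the monosodium alkoxide of a C2-symmetric diol, whose two hydroxyls are equivalent, so that only recovered diol and bis-ether need to be separated and no stereocentre is touched.

**Step 4**
Reactants: 6 (3R,4R)-4-(methoxymethoxy)hexa-1,5-dien-3-ol
Product: 7 (4R)-4-(methoxymethoxy)hexa-1,5-dien-3-one
Conditions: Dess–Martin periodinane, CH2Cl2, 0 °C to rt; used at once
Reagents that add atoms: none
Why: Dess–Martin oxidation of the secondary allylic alcohol under non-enolising conditions should give the vinyl ketone without moving the beta,gamma double bond or disturbing the oxygen-bearing stereocentre.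

**Step 5**
Reactants: 4 2-methoxy-4,6-dimethylphenol; 7 (4R)-4-(methoxymethoxy)hexa-1,5-dien-3-one
Product: 9 (1S,4S,7S)-3,3-dimethoxy-7-[(2R)-2-(methoxymethoxy)but-3-enoyl]-1,5-dimethylbicyclo[2.2.2]oct-5-en-2-one, via 6,6-dimethoxy-2,4-dimethylcyclohexa-2,4-dien-1-one 8 (not isolated)
Conditions: 4 (1.5 equiv), PhI(OAc)2, MeOH, 0 °C; then 7, 0 to 50 °C
Reagents that add atoms: methanol, CO
Why: Oxidative dearomatisation gives the masked ortho-benzoquinone 8, whose Diels–Alder reaction with vinyl ketones is ortho- and endo-selective, so the acyl-bearing carbon bonds to the methyl-bearing dienone carbon next to C=O (C5–C10, C6–C7) and the acyl group lies syn to the new C1=C11 alkene; the C3 centre of 7 is carried in unchanged and sets the absolute configuration once the diastereomeric endo adduct from the other face of 8 is removed by chromatography.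

**Step 6**
Reactants: 9 the Diels–Alder ketone
Product: 10 (1S,4S,7S)-7-[(2S,3R)-2-hydroxy-3-(methoxymethoxy)pent-4-en-2-yl]-3,3-dimethoxy-1,5-dimethylbicyclo[2.2.2]oct-5-en-2-one
Conditions: MeMgBr (1.1 equiv), THF, −78 °C
Reagents that add atoms: methylmagnesium bromide, C[Mg]Br
Why: Chelation-controlled (Cram chelate) Grignard addition in which magnesium bridges the C4 ketone and the C3 methoxymethyl ether and methyl enters anti to the vinyl group, the same face being the Felkin–Anh face with respect to C5 (C10 anti to the nucleophile), while the other ketone (C9) lies between two fully substituted carbons and should not compete at −78 °C.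

**Step 7**
Reactants: 10 the tertiary alcohol
Product: 12 (1S,3R,4S,8S)-3-hydroxy-8-[(2S,3R)-2-hydroxy-3-(methoxymethoxy)pent-4-en-2-yl]-4,6-dimethylbicyclo[2.2.2]oct-5-en-2-one, via ketal carbinol 11 (not isolated)
Conditions: NaBH4, MeOH, 0 °C; then 1 M aq. HCl, THF, rt
Reagents that add atoms: water, O
Why: Borohydride reduction of the hindered alpha,alpha-dimethoxy ketone from the less encumbered alkene side gives carbinol 11 (its configuration is lost in step 8, so either epimer serves), and dilute acid then hydrolyses the dimethyl ketal, which is far more labile than the methoxymethyl ether, to the alpha-hydroxy ketone.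

**Step 8**
Reactants: 12 the alpha-hydroxy ketone
Product: 13 (1S,4S,8S)-8-[(2S,3R)-2-hydroxy-3-(methoxymethoxy)pent-4-en-2-yl]-4,6-dimethylbicyclo[2.2.2]oct-5-en-2-one
Conditions: SmI2 (4 equiv), THF/MeOH, −78 °C to rt
Reagents that add atoms: none
Why: Samarium diiodide reduction of an alpha-heterosubstituted ketone (ketyl, second electron transfer, beta-elimination of hydroxide, protonation of the samarium enolate) removes the C9 oxygen and leaves the C8 ketone, the same cleavage that strips alpha-alkoxy groups from bicyclo[2.2.2]octenones of this kind.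

**Step 9**
Reactants: 13 the bicyclooctenone with the syn side chain
Product: 14 (3S,4aS,5S,6R,8aS)-5-hydroxy-6-(methoxymethoxy)-5,8a-dimethyl-3-(prop-1-en-2-yl)-3,4,4a,5,6,8a-hexahydronaphthalen-2(1H)-one
Conditions: second-generation Grubbs catalyst (H2IMes)(PCy3)Cl2Ru=CHPh (10 mol %), ethylene (1 atm), toluene (0.005 M), 60 °C
Reagents that add atoms: ethylene, C=C
Why: Proposed new method: ring-rearrangement metathesis is established for unsubstituted bridge alkenes of bicyclo[2.2.2]octenes but not for a methyl-bearing, trisubstituted one; the ruthenium methylidene kept alive by ethylene should add to the strained C1=C11 bond with CH2 going to the more substituted C11 and the metal to C1, and cycloreversion, driven by release of the bicyclic strain, leaves the isopropenyl group on C7 and a carbene on C1. This carbene closes ring A by ring-closing metathesis onto the C2 vinyl group (six-membered ring, endocyclic C1=C2), which is possible only because the side chain is syn to the bridge alkene. If the catalyst loads first on the terminal vinyl group, the C2 carbene can add across C1=C11 in the same six-ring sense and ethylene then frees C11 as the isopropenyl group, so both entries converge on 14. The closest known reactions are the ring-opening/ring-closing metathesis of unsubstituted bicyclo[2.2.2]octene bridges to cis-decalins and the ring opening of trisubstituted norbornenes and cyclobutenes. No stereocentre is formed: C5, C10 and C7 are the centres of the bicycle, so ring A is cis-fused and the isopropenyl group on C7 is cis to C1, that is, epimeric to the target. The step needs ring closure to win over oligomerisation through the vinyl group, which the endo geometry, high dilution and ethylene should secure.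

**Step 10**
Reactants: 14 the 1,11-diene
Product: 15 (3S,4aS,5S,6R,8aR)-5-hydroxy-6-(methoxymethoxy)-5,8a-dimethyl-3-(propan-2-yl)octahydronaphthalen-2(1H)-one
Conditions: H2 (1 atm), Pd/C, EtOAc, rt
Reagents that add atoms: none
Why: Heterogeneous hydrogenation saturates the cis-disubstituted ring alkene and the isopropenyl group; C1, C2 and C11 are not stereogenic afterwards, so facial selectivity is irrelevant, and any drift at C7 is corrected in step 11.

**Step 11**
Reactants: 15 the 7-epi ketone
Product: 16 (3R,4aS,5S,6R,8aR)-5-hydroxy-6-(methoxymethoxy)-5,8a-dimethyl-3-(propan-2-yl)octahydronaphthalen-2(1H)-one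
Conditions: NaOMe (0.5 equiv), MeOH, rt
Reagents that add atoms: none
Why: Thermodynamic epimerisation through the C7/C8 enolate: in the cis-decalin chair that keeps the C10 and C4 methyl groups apart, the target configuration has the isopropyl group equatorial whereas the 7-epimer must hold it axial against C4, so the equilibrium should lie on the side of 16, and no beta-leaving group or retro-aldol path is present.

**Step 12**
Reactants: 16 the C7-equilibrated ketone
Product: 17 (3R,4aS,5S,6R,8aR)-5,6-dihydroxy-5,8a-dimethyl-3-(propan-2-yl)octahydronaphthalen-2(1H)-one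
Conditions: 6 M aq. HCl, THF, 40 °C
Reagents that add atoms: none
Why: Acid hydrolysis of the methoxymethyl acetal in an aqueous medium, so that the oxocarbenium ion is taken by water and not by the neighbouring tertiary hydroxyl; the acid keeps C7 at its thermodynamic configuration.

**Step 13**
Reactants: 18 angelic acid
Product: 19 (2Z)-2-methylbut-2-en-1-ol
Conditions: LiAlH4, Et2O, 0 °C
Reagents that add atoms: none
Why: Hydride reduction of the carboxylic acid to the allylic alcohol (1,2-reduction of an alkyl-substituted acrylic acid) with retention of the Z geometry.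

**Step 14**
Reactants: 19 (2Z)-2-methylbut-2-en-1-ol
Product: 20 [(2R,3S)-2,3-dimethyloxiran-2-yl]methanol
Conditions: Ti(OiPr)4 (10 mol %), D-(−)-diethyl tartrate (12 mol %), tBuOOH, 4 Å molecular sieves, CH2Cl2, −20 °C
Reagents that add atoms: tert-butyl hydroperoxide, CC(C)(C)OO
Why: Sharpless asymmetric epoxidation, in which the D-(−)-tartrate ligand directs oxygen to the face that gives the 2R epoxy alcohol (the L-(+)-ligand gives 2S-glycidols) and the syn addition keeps CH2OH and the C3 methyl cis.

**Step 15**
Reactants: 20 the epoxy alcohol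
Product: 21 (2S,3S)-2,3-dimethyloxirane-2-carboxylic acid
Conditions: RuCl3 (cat.), NaIO4, MeCN/EtOAc/H2O, rt
Reagents that add atoms: water, O
Why: Ruthenium tetroxide oxidation (RuCl3/NaIO4) of a primary epoxy alcohol to the glycidic acid, which spares the epoxide; the change of the C2 descriptor from R to S is only a change of priorities.

**Step 16**
Reactants: 17 the diol; 21 (2S,3S)-2,3-dimethyloxirane-2-carboxylic acid
Product: 23 (1S,2R,4aR,7R,8aS)-1-hydroxy-1,4a-dimethyl-6-oxo-7-(propan-2-yl)decahydronaphthalen-2-yl (2S,3S)-2,3-dimethyloxirane-2-carboxylate, via mixed anhydride 22 (not isolated)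
Conditions: 21, 2,4,6-trichlorobenzoyl chloride, Et3N, THF, rt; then 17, DMAP, toluene, rt
Reagents that add atoms: none
Why: Yamaguchi esterification, in which DMAP transfers the aliphatic acyl group of 22 to the secondary C3 hydroxyl while the tertiary C4 hydroxyl stays free and the mild base leaves the epoxide and all stereocentres alone.

**Step 17**
Reactants: 23 the C3 ester
Product: 24 (1S,2R,4aR,7R,8aS)-1-(acetyloxy)-1,4a-dimethyl-6-oxo-7-(propan-2-yl)decahydronaphthalen-2-yl (2S,3S)-2,3-dimethyloxirane-2-carboxylate (CNP0221066.1)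
Conditions: Ac2O, DMAP, Et3N, CH2Cl2, 40 °C
Reagents that add atoms: acetic anhydride, CC(=O)OC(C)=O
Why: DMAP-catalysed (Steglich-type) acetylation of the tertiary hydroxyl under non-acidic conditions that spare the epoxide; the C3 ester cannot wander because migration to a tertiary oxygen is uphill.

**Compound list**
1 | 2-methoxy-4-methylphenol (creosol) | Cc1ccc(O)c(OC)c1 | starting material
2 | 2-hydroxy-3-methoxy-5-methylbenzaldehyde | Cc1cc(C=O)c(O)c(OC)c1 | intermediate
3 | 2-(hydroxymethyl)-6-methoxy-4-methylphenol | Cc1cc(CO)c(O)c(OC)c1 | intermediate (not isolated)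
4 | 2-methoxy-4,6-dimethylphenol | Cc1cc(C)c(O)c(OC)c1 | intermediate
5 | (3R,4R)-hexa-1,5-diene-3,4-diol | C=C[C@@H](O)[C@H](O)C=C | starting material
6 | (3R,4R)-4-(methoxymethoxy)hexa-1,5-dien-3-ol | C=C[C@@H](O)[C@H](OCOC)C=C | intermediate
7 | (4R)-4-(methoxymethoxy)hexa-1,5-dien-3-one | C=C[C@@H](OCOC)C(=O)C=C | intermediate
8 | 6,6-dimethoxy-2,4-dimethylcyclohexa-2,4-dien-1-one | COC1(OC)C=C(C)C=C(C)C1=O | intermediate (not isolated)
9 | (1S,4S,7S)-3,3-dimethoxy-7-[(2R)-2-(methoxymethoxy)but-3-enoyl]-1,5-dimethylbicyclo[2.2.2]oct-5-en-2-one (acyl group syn to the alkene) | C=C[C@@H](OCOC)C(=O)[C@H]1C[C@@H]2C(OC)(OC)C(=O)[C@@]1(C)C=C2C | intermediate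
10 | (1S,4S,7S)-7-[(2S,3R)-2-hydroxy-3-(methoxymethoxy)pent-4-en-2-yl]-3,3-dimethoxy-1,5-dimethylbicyclo[2.2.2]oct-5-en-2-one | C=C[C@@H](OCOC)[C@@](C)(O)[C@H]1C[C@@H]2C(OC)(OC)C(=O)[C@@]1(C)C=C2C | intermediate
11 | (1S,2R,4S,7S)-7-[(2S,3R)-2-hydroxy-3-(methoxymethoxy)pent-4-en-2-yl]-3,3-dimethoxy-1,5-dimethylbicyclo[2.2.2]oct-5-en-2-ol (hydroxyl on the side of the saturated bridge) | C=C[C@@H](OCOC)[C@@](C)(O)[C@H]1C[C@@H]2C(OC)(OC)[C@H](O)[C@@]1(C)C=C2C | intermediate (not isolated)
12 | (1S,3R,4S,8S)-3-hydroxy-8-[(2S,3R)-2-hydroxy-3-(methoxymethoxy)pent-4-en-2-yl]-4,6-dimethylbicyclo[2.2.2]oct-5-en-2-one | C=C[C@@H](OCOC)[C@@](C)(O)[C@H]1C[C@@H]2C(=O)[C@H](O)[C@@]1(C)C=C2C | intermediate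
13 | (1S,4S,8S)-8-[(2S,3R)-2-hydroxy-3-(methoxymethoxy)pent-4-en-2-yl]-4,6-dimethylbicyclo[2.2.2]oct-5-en-2-one (side chain syn to the alkene) | C=C[C@@H](OCOC)[C@@](C)(O)[C@H]1C[C@@H]2C(=O)C[C@@]1(C)C=C2C | intermediate
14 | (3S,4aS,5S,6R,8aS)-5-hydroxy-6-(methoxymethoxy)-5,8a-dimethyl-3-(prop-1-en-2-yl)-3,4,4a,5,6,8a-hexahydronaphthalen-2(1H)-one | O[C@]1(C)[C@H](OCOC)C=C[C@]2(C)CC(=O)[C@H](C(C)=C)C[C@@H]21 | intermediate
15 | (3S,4aS,5S,6R,8aR)-5-hydroxy-6-(methoxymethoxy)-5,8a-dimethyl-3-(propan-2-yl)octahydronaphthalen-2(1H)-one | O[C@]1(C)[C@H](OCOC)CC[C@]2(C)CC(=O)[C@H](C(C)C)C[C@@H]21 | intermediate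
16 | (3R,4aS,5S,6R,8aR)-5-hydroxy-6-(methoxymethoxy)-5,8a-dimethyl-3-(propan-2-yl)octahydronaphthalen-2(1H)-one | O[C@]1(C)[C@H](OCOC)CC[C@]2(C)CC(=O)[C@@H](C(C)C)C[C@@H]21 | intermediate
17 | (3R,4aS,5S,6R,8aR)-5,6-dihydroxy-5,8a-dimethyl-3-(propan-2-yl)octahydronaphthalen-2(1H)-one | O[C@]1(C)[C@H](O)CC[C@]2(C)CC(=O)[C@@H](C(C)C)C[C@@H]21 | intermediate
18 | angelic acid, (2Z)-2-methylbut-2-enoic acid | C/C=C(/C)C(=O)O | starting material
19 | (2Z)-2-methylbut-2-en-1-ol | C/C=C(/C)CO | intermediate
20 | [(2R,3S)-2,3-dimethyloxiran-2-yl]methanol | OC[C@@]1(C)O[C@H]1C | intermediate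
21 | (2S,3S)-2,3-dimethyloxirane-2-carboxylic acid | OC(=O)[C@@]1(C)O[C@H]1C | intermediate
22 | (2S,3S)-2,3-dimethyloxirane-2-carboxylic 2,4,6-trichlorobenzoic anhydride | O=C(OC(=O)c1c(Cl)cc(Cl)cc1Cl)[C@@]2(C)O[C@H]2C | intermediate (not isolated)
23 | (1S,2R,4aR,7R,8aS)-1-hydroxy-1,4a-dimethyl-6-oxo-7-(propan-2-yl)decahydronaphthalen-2-yl (2S,3S)-2,3-dimethyloxirane-2-carboxylate | O[C@]1(C)[C@H](OC(=O)[C@@]3(C)O[C@H]3C)CC[C@]2(C)CC(=O)[C@@H](C(C)C)C[C@@H]21 | intermediate
24 | (1S,2R,4aR,7R,8aS)-1-(acetyloxy)-1,4a-dimethyl-6-oxo-7-(propan-2-yl)decahydronaphthalen-2-yl (2S,3S)-2,3-dimethyloxirane-2-carboxylate | CC(=O)O[C@]1(C)[C@H](OC(=O)[C@@]2(C)O[C@H]2C)CC[C@]2(C)CC(=O)[C@@H](C(C)C)C[C@@H]21 | target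

**Step count**
Total: 17 steps. Longest linear sequence: 12 steps (1, 2, 5, 6, 7, 8, 9, 10, 11, 12, 16, 17).

**Steps most likely to fail**

Step 9 (Proposed new method). The carbene may load only on the terminal vinyl group while the hindered trisubstituted bridge alkene stays closed, so that side-chain dimers build up instead of ring A. The fallback opens the bridge oxidatively and closes ring A by an ordinary diene ring-closing metathesis. It sets out from 11, isolated from step 7 by leaving out the acid treatment. Ozone (CH2Cl2/MeOH, −78 °C, Sudan red 7B end point, then Me2S) should cleave the electron-rich trisubstituted bridge alkene ahead of the allylic-ether vinyl group and give the keto aldehyde F1, which is expected to rest as the lactol with the C4 hydroxyl. Excess Ph3P=CH2 in THF methylenates both carbonyls to the triene F2. The second-generation Grubbs catalyst in CH2Cl2 at 40 °C joins the C10 and C3 vinyl groups to the cis-decalin ketal F3. Dilute aqueous HCl in THF frees the C8 ketone to give the alpha-hydroxy ketone F4, and SmI2 as in step 8 returns to the route at 14. Should C7 epimerise during the Wittig step, both epimers converge at 16.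

Step 5. The dienone 7, which cannot be used in large excess, may be lost to methanol addition or oligomerisation before the hindered dienone 8 captures it, or the two endo adducts may form without facial preference and co-elute. The fallback uses a simple dienophile in excess and sets C3 by reagent control. It sets out from 4: the same oxidation (PhI(OAc)2, MeOH), run with acrolein (10 equiv), gives the racemic endo aldehyde F5. [(Z)-3-(Methoxymethoxy)allyl]diisopinocampheylborane, made from allyl methoxymethyl ether, sec-BuLi, (−)-B-methoxydiisopinocampheylborane (from (+)-alpha-pinene) and BF3·OEt2 in THF at −78 °C, adds to the aldehyde to give the borinate F6. Oxidative work-up (NaOH, H2O2) then gives the syn alcohol F7 from the (1S,4S,7S) aldehyde, together with the diastereomer from its enantiomer, which is separated here or after oxidation. Dess–Martin oxidation of F7 returns to the route at 9.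

Step 17. Acylation of the hindered axial tertiary hydroxyl next to the bulky C3 ester may be too slow, and forcing it invites elimination or attack on the epoxide. The fallback reverses the order of the two acylations and sets out from 17. Trimethyl orthoacetate with pyridinium p-toluenesulfonate in CH2Cl2 gives the cyclic orthoester F8. Brief treatment with aqueous acetic acid opens it kinetically to the axial, tertiary acetate F9 with the C3 hydroxyl free. Yamaguchi esterification of F9 with 21 (through 22, as in step 16) returns to the route at 24.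

**Further compounds**
F1 | step 9 | 4-acetyl-6-hydroxy-2-[(2S,3R)-2-hydroxy-3-(methoxymethoxy)pent-4-en-2-yl]-5,5-dimethoxy-1-methylcyclohexane-1-carbaldehyde (ring stereocentres as in 11) | C=C[C@@H](OCOC)[C@@](C)(O)[C@H]1C[C@@H](C(C)=O)C(OC)(OC)[C@H](O)[C@@]1(C)C=O
F2 | step 9 | 2-ethenyl-3-[(2S,3R)-2-hydroxy-3-(methoxymethoxy)pent-4-en-2-yl]-6,6-dimethoxy-2-methyl-5-(prop-1-en-2-yl)cyclohexan-1-ol (ring stereocentres as in 11) | C=C[C@@H](OCOC)[C@@](C)(O)[C@H]1C[C@@H](C(C)=C)C(OC)(OC)[C@H](O)[C@@]1(C)C=C
F3 | step 9 | 2,2-dimethoxy-6-(methoxymethoxy)-5,8a-dimethyl-3-(prop-1-en-2-yl)-1,2,3,4,4a,5,6,8a-octahydronaphthalene-1,5-diol (stereocentres as in 14, C1 carbinol as in 11) | O[C@]1(C)[C@H](OCOC)C=C[C@]2(C)[C@@H](O)C(OC)(OC)[C@H](C(C)=C)C[C@@H]21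
F4 | step 9 | 1,5-dihydroxy-6-(methoxymethoxy)-5,8a-dimethyl-3-(prop-1-en-2-yl)-3,4,4a,5,6,8a-hexahydronaphthalen-2(1H)-one (stereocentres as in F3) | O[C@]1(C)[C@H](OCOC)C=C[C@]2(C)[C@@H](O)C(=O)[C@H](C(C)=C)C[C@@H]21
F5 | step 5 | racemic 3,3-dimethoxy-1,5-dimethyl-2-oxobicyclo[2.2.2]oct-5-ene-7-carbaldehyde (formyl group syn to the alkene; the (1S,4S,7S) enantiomer shown leads to 9) | O=C[C@H]1C[C@@H]2C(OC)(OC)C(=O)[C@@]1(C)C=C2C
F6 | step 5 | diisopinocampheylborinate of F7 | C=C[C@@H](OCOC)[C@H](OB([C@@H]3C[C@@H]4C[C@H]([C@H]3C)C4(C)C)[C@@H]3C[C@@H]4C[C@H]([C@H]3C)C4(C)C)[C@H]1C[C@@H]2C(OC)(OC)C(=O)[C@@]1(C)C=C2C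
F7 | step 5 | (1S,4S,7S)-7-[(1R,2R)-1-hydroxy-2-(methoxymethoxy)but-3-en-1-yl]-3,3-dimethoxy-1,5-dimethylbicyclo[2.2.2]oct-5-en-2-one | C=C[C@@H](OCOC)[C@H](O)[C@H]1C[C@@H]2C(OC)(OC)C(=O)[C@@]1(C)C=C2C
F8 | step 17 | cyclic methyl orthoacetate of diol 17 across O3 and O4 (mixture at the orthoester carbon) | O1[C@]2(C)[C@H](OC1(C)OC)CC[C@]3(C)CC(=O)[C@@H](C(C)C)C[C@@H]32
F9 | step 17 | (1S,2R,4aR,7R,8aS)-2-hydroxy-1,4a-dimethyl-6-oxo-7-(propan-2-yl)decahydronaphthalen-1-yl acetate | CC(=O)O[C@]1(C)[C@H](O)CC[C@]2(C)CC(=O)[C@@H](C(C)C)C[C@@H]21
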